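**Retrosynthetic overview**

1. Locants: C1 lactone C=O, C2 its CH2, C3 CH–OO, C4 C(CH3)–O(lactone), C5 ring CH2, C6 C(CH3)(C16H33)–OO. Enabling feature: the γ-lactone O–C1(=O)–C2–C3–C4, with its ring oxygen on quaternary C4, is the Baeyer–Villiger image of a cyclobutanone C1–C2–C3–C4; C3 carries an oxygen β to C1, so C4=C1=O is a ketene, C2=C3–O an enol ether, and C5–C6–O (C6 is 1,3 to C4) a three-atom tether.
2. Target 19 ⇐ diimide reduction and cross-metathesis (C16 chain) ⇐ allyl peroxide 16 ⇐ peroxycarbenium allylation of cyclic methoxy peroxyketal 14 (sets C6) ⇐ H2O2/MeOH ketalization and intramolecular hydroperoxide oxa-Michael addition (closes the 1,2-dioxane, sets C3) on keto butenolide 12.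
3. 12 ⇐ alcohol oxidation and E1cB opening of the temporary tetrahydrofuran of ether-lactone 10 ⇐ Baeyer–Villiger ring expansion of cyclobutanone 9.
4. 9 ⇐ intramolecular ketene–enol ether [2+2] cycloaddition (forms C1–C2 and C3–C4, sets C4 from a sacrificial C6–H stereocenter) ⇐ vinyloxy carboxylate 6 ⇐ propionitrile, (S)-propylene oxide, vinyl acetate.
5. Ring order: tetrahydrofuran and cyclobutanone together (step 4), γ-lactone by ring expansion (step 5), tetrahydrofuran opened (step 6), 1,2-dioxane (step 8).

Key step: step 4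

Remark (assumption): the tether methyl group is taken to occupy the exo face in the key cycloaddition; this is what fixes (S)-propylene oxide as the chirality source.

**Route**

Step 1
Reactants: 1 propionitrile; 2 (S)-propylene oxide
Product: 3 (4S)-4-hydroxy-2-methylpentanenitrile (both C2 epimers)
Conditions: LDA, THF, –78 °C; then 2, –78 °C → rt; aq. NH4Cl
Reagents that add atoms: none
Why: Epoxide opening by an α-lithiated nitrile occurs by SN2 attack at the CH2 terminus, so the carbinol carbon (the future sacrificial C6) keeps its configuration, and the C2 epimers are irrelevant because this carbon becomes the sp2 ketene carbon.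

Step 2
Reactants: 3 (4S)-4-hydroxy-2-methylpentanenitrile; 4 vinyl acetate
Product: 5 (4S)-4-(ethenyloxy)-2-methylpentanenitrile
Conditions: [Ir(cod)Cl]2 (1 mol%), Na2CO3 (0.6 equiv), toluene, 100 °C
Reagents that add atoms: none
Why: Iridium-catalysed transfer vinylation of alcohols with vinyl acetate is general for secondary alcohols and touches neither the stereocenter nor the nitrile.

Step 3
Reactants: 5 (4S)-4-(ethenyloxy)-2-methylpentanenitrile
Product: 6 potassium (4S)-4-(ethenyloxy)-2-methylpentanoate
Conditions: KOH (1.2 equiv), EtOH/H2O, 100 °C (sealed); evaporate and dry, salt used as such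
Reagents that add atoms: potassium hydroxide, [K+].[OH-]; water, O
Why: Alkaline nitrile hydrolysis gives the carboxylate directly, and keeping it as the salt avoids the acid that the base-stable vinyl ether would not survive.

Step 4
Reactants: 6 potassium (4S)-4-(ethenyloxy)-2-methylpentanoate
Product: 9 (1S,3S,5S)-3,5-dimethyl-2-oxabicyclo[3.2.0]heptan-6-one, via acyloxypyridinium iodide 7 (not isolated), via ketene 8 (not isolated)
Conditions: 2-chloro-1-methylpyridinium iodide, Et3N, MeCN, 80 °C, slow addition of 6 (high dilution)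
Reagents that add atoms: none
Why: O-acylation of the pyridinium salt and elimination by Et3N should generate the methyl(alkyl)ketene 8, whose electrophilic carbonyl carbon C1 is attacked by the nucleophilic terminal CH2 (C2) of the enol ether while the oxygen-bearing C3 closes onto the ketene α-carbon C4 in an asynchronous thermal [2+2] cycloaddition. The closest known reaction types are the intramolecular ketene–alkene [2+2] cycloaddition across a three-atom tether and the intermolecular cycloaddition of dialkylketenes with vinyl ethers to 3-alkoxycyclobutanones. Both rings close in the same cycloaddition event, the five-membered oxacycle through C3–C4 across the C5–C6–O tether and the four-membered ring through C1–C2, and only the cis-fused bicyclo[3.2.0] skeleton is geometrically accessible. C3 and C4 are created together, cis by ring fusion, and their absolute sense is relayed from C6, whose methyl group should take the exo (convex) face away from the forming four-membered ring, which translates (S)-C6 into (S)-C4. The step needs fused rather than bridged regiochemistry, secured by the enol-ether polarization, and cyclization rather than ketene dimerization, secured by the disubstituted ketene and slow addition at high dilution; a minor endo-methyl diastereomer would be removed by chromatography here or at 10.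

Step 5
Reactants: 9 (1S,3S,5S)-3,5-dimethyl-2-oxabicyclo[3.2.0]heptan-6-one
Product: 10 (3aS,5S,6aS)-5,6a-dimethyltetrahydrofuro[3,2-b]furan-2(3H)-one
Conditions: mCPBA, CH2Cl2, 0 °C → rt
Reagents that add atoms: mCPBA, OOC(=O)c1cccc(Cl)c1
Why: Baeyer–Villiger oxidation of a cyclobutanone is driven by strain release, and the quaternary C4 migrates in preference to the CH2 with retention, which places the lactone oxygen on C4.

Step 6
Reactants: 10 (3aS,5S,6aS)-5,6a-dimethyltetrahydrofuro[3,2-b]furan-2(3H)-one
Product: 11 (5S)-5-[(2S)-2-hydroxypropyl]-5-methylfuran-2(5H)-one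
Conditions: LiHMDS (1.2 equiv), THF, –78 → 0 °C; AcOH, –78 °C; used crude
Reagents that add atoms: none
Why: E1cB β-elimination (retro-oxa-Michael) from the lactone enolate should open the tetrahydrofuran because, with a full equivalent of base, the secondary alkoxide is the more stable anion, and cold protonation then delivers the hydroxy butenolide with C4 untouched.

Step 7
Reactants: 11 (5S)-5-[(2S)-2-hydroxypropyl]-5-methylfuran-2(5H)-one
Product: 12 (5S)-5-methyl-5-(2-oxopropyl)furan-2(5H)-one
Conditions: Dess–Martin periodinane, CH2Cl2, rt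
Reagents that add atoms: none
Why: Dess–Martin oxidation of the secondary alcohol is base-free, so the sacrificial C6 stereocenter is erased without triggering re-closure by oxa-Michael addition.

Step 8
Reactants: 12 (5S)-5-methyl-5-(2-oxopropyl)furan-2(5H)-one
Product: 14 (4aS,7aS)-3-methoxy-3,4a-dimethyltetrahydrofuro[3,2-c][1,2]dioxin-6(3H)-one (both C3 epimers), via hydroperoxy ketal 13 (not isolated)
Conditions: urea·H2O2, Sc(OTf)3 (cat.), MeOH, rt; concentrate; Et2NH (cat.), CF3CH2OH, rt
Reagents that add atoms: urea–hydrogen peroxide, NC(N)=O.OO; methanol, CO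
Why: Acid-catalysed hydroperoxyketalization of the methyl ketone followed by amine-promoted intramolecular oxa-Michael addition of the hydroperoxide to the butenolide should close the 1,2-dioxane, and the tether delivers oxygen to the face of C3 syn to C5, so the ring fusion is cis and C3 is set from C4 (the ketal center converges in step 9).

Step 9
Reactants: 14 (4aS,7aS)-3-methoxy-3,4a-dimethyltetrahydrofuro[3,2-c][1,2]dioxin-6(3H)-one; 15 allyltrimethylsilane
Product: 16 (3R,4aS,7aS)-3,4a-dimethyl-3-(prop-2-en-1-yl)tetrahydrofuro[3,2-c][1,2]dioxin-6(3H)-one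
Conditions: TiCl4 (1.1 equiv), CH2Cl2, –78 °C
Reagents that add atoms: none
Why: Lewis-acid ionization of the peroxyketal gives a cyclic peroxycarbenium ion that is trapped by the allylsilane (Hosomi–Sakurai-type allylation of peroxyketals), and attack through the chair-like transition state of the half-chair with the C4–O bond pseudoaxial and the C4 methyl pseudoequatorial should place the allyl group cis to the lactone oxygen, away from a syn-axial clash with the C4 methyl, which sets C6 with the two methyl groups cis.

Step 10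
Reactants: 16 (3R,4aS,7aS)-3,4a-dimethyl-3-(prop-2-en-1-yl)tetrahydrofuro[3,2-c][1,2]dioxin-6(3H)-one; 17 1-pentadecene
Product: 18 (3R,4aS,7aS)-3-(hexadec-2-en-1-yl)-3,4a-dimethyltetrahydrofuro[3,2-c][1,2]dioxin-6(3H)-one (E/Z mixture)
Conditions: Grubbs II (5 mol%), 17 (4 equiv), CH2Cl2, 40 °C
Reagents that add atoms: none
Why: Olefin cross-metathesis of the monosubstituted allyl group with an excess of terminal alkene is reliable, ruthenium carbenes tolerate dialkyl peroxides, and the alkene geometry is irrelevant.

Step 11
Reactants: 18 (3R,4aS,7aS)-3-(hexadec-2-en-1-yl)-3,4a-dimethyltetrahydrofuro[3,2-c][1,2]dioxin-6(3H)-one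
Product: 19 (3R,4aS,7aS)-3-hexadecyl-3,4a-dimethyltetrahydrofuro[3,2-c][1,2]dioxin-6(3H)-one (target)
Conditions: dipotassium azodicarboxylate, AcOH, MeOH/CH2Cl2, 0 °C → rt
Reagents that add atoms: none
Why: Diimide reduction saturates the isolated C=C bond without cleaving the O–O bond, which catalytic hydrogenation would not spare.

**Compound list**

1 | propionitrile | CCC#N | starting material
2 | (S)-propylene oxide [(2S)-2-methyloxirane] | C[C@H]1CO1 | starting material
3 | (4S)-4-hydroxy-2-methylpentanenitrile (both C2 epimers) | C[C@H](O)CC(C)C#N | intermediate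
4 | vinyl acetate | CC(=O)OC=C | starting material
5 | (4S)-4-(ethenyloxy)-2-methylpentanenitrile | C[C@H](OC=C)CC(C)C#N | intermediate
6 | potassium (4S)-4-(ethenyloxy)-2-methylpentanoate | C[C@H](OC=C)CC(C)C(=O)[O-].[K+] | intermediate
7 | 2-{[(4S)-4-(ethenyloxy)-2-methylpentanoyl]oxy}-1-methylpyridin-1-ium iodide | C[C@H](OC=C)CC(C)C(=O)Oc1cccc[n+]1C.[I-] | intermediate (not isolated)
8 | (4S)-4-(ethenyloxy)-2-methylpent-1-en-1-one (ketene) | C[C@H](OC=C)CC(C)=C=O | intermediate (not isolated)
9 | (1S,3S,5S)-3,5-dimethyl-2-oxabicyclo[3.2.0]heptan-6-one | C[C@H]1C[C@]2(C)C(=O)C[C@@H]2O1 | intermediate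
10 | (3aS,5S,6aS)-5,6a-dimethyltetrahydrofuro[3,2-b]furan-2(3H)-one | C[C@H]1C[C@]2(C)OC(=O)C[C@@H]2O1 | intermediate
11 | (5S)-5-[(2S)-2-hydroxypropyl]-5-methylfuran-2(5H)-one | C[C@H](O)C[C@]1(C)OC(=O)C=C1 | intermediate
12 | (5S)-5-methyl-5-(2-oxopropyl)furan-2(5H)-one | CC(=O)C[C@]1(C)OC(=O)C=C1 | intermediate
13 | (5S)-5-(2-hydroperoxy-2-methoxypropyl)-5-methylfuran-2(5H)-one (both ketal epimers) | COC(C)(OO)C[C@]1(C)OC(=O)C=C1 | intermediate (not isolated)
14 | (4aS,7aS)-3-methoxy-3,4a-dimethyltetrahydrofuro[3,2-c][1,2]dioxin-6(3H)-one (both C3 epimers) | COC1(C)C[C@]2(C)OC(=O)C[C@@H]2OO1 | intermediate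
15 | allyltrimethylsilane | C=CC[Si](C)(C)C | starting material
16 | (3R,4aS,7aS)-3,4a-dimethyl-3-(prop-2-en-1-yl)tetrahydrofuro[3,2-c][1,2]dioxin-6(3H)-one | C=CC[C@]1(C)C[C@]2(C)OC(=O)C[C@@H]2OO1 | intermediate
17 | 1-pentadecene | CCCCCCCCCCCCCC=C | starting material
18 | (3R,4aS,7aS)-3-(hexadec-2-en-1-yl)-3,4a-dimethyltetrahydrofuro[3,2-c][1,2]dioxin-6(3H)-one (E/Z) | CCCCCCCCCCCCCC=CC[C@]1(C)C[C@]2(C)OC(=O)C[C@@H]2OO1 | intermediate
19 | (3R,4aS,7aS)-3-hexadecyl-3,4a-dimethyltetrahydrofuro[3,2-c][1,2]dioxin-6(3H)-one | CCCCCCCCCCCCCCCC[C@]1(C)C[C@]2(C)OC(=O)C[C@@H]2OO1 | target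

**Step count and risks**

Total step count: 11. Longest linear sequence: 11 steps (from 1 and 2).

Steps most likely to fail:

Step 4 (key step). The facial discrimination exerted by the single C6 methyl group may be weak (the endo-methyl diastereomer leads into the enantiomeric series), the ketene may dimerize, or the vinyl ether may be lost to adventitious acid. The fallback sets out from 6 and returns at 9. Compound 6 is coupled with pyrrolidine (EDC·HCl, HOBt, CH2Cl2) to 1-[(4S)-4-(ethenyloxy)-2-methylpentanoyl]pyrrolidine F1. Tf2O and 2,4,6-collidine in CH2Cl2 at –78 → 0 °C convert it into N-[(4S)-4-(ethenyloxy)-2-methylpent-1-en-1-ylidene]pyrrolidinium triflate F2. This keteniminium ion is a much stronger electrophile than the ketene and should cyclize well below room temperature, through a tighter stepwise cationic transition state, to 1-[(1S,3S,5R)-3,5-dimethyl-2-oxabicyclo[3.2.0]heptan-6-ylidene]pyrrolidinium triflate F3. Hydrolysis with aqueous NaHCO3 gives 9. Should the cycloaddition prove to favour the endo-methyl isomer, (R)-propylene oxide would be used in step 1.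

Step 9. Allyl transfer to the peroxycarbenium ion may show poor facial selectivity, or the Lewis acid may induce O–O heterolysis and fragmentation instead of ionizing the C–OMe bond. The fallback sets out from 12 and returns at 19, replacing steps 8–11. Wittig olefination of 12 with the ylide from hexadecyltriphenylphosphonium bromide (NaHMDS, THF, –78 °C → rt) gives (5S)-5-methyl-5-(2-methyloctadec-2-en-1-yl)furan-2(5H)-one F5. Isayama–Mukaiyama hydroperoxysilylation (Co(thd)2 cat., O2, Et3SiH, ClCH2CH2Cl) gives (5S)-5-methyl-5-{2-methyl-2-[(triethylsilyl)peroxy]octadecyl}furan-2(5H)-one F6. Desilylation (cat. HCl, MeOH) gives (5S)-5-(2-hydroperoxy-2-methyloctadecyl)-5-methylfuran-2(5H)-one F7, and Et2NH in CF3CH2OH closes the dioxane by oxa-Michael addition. This gives 19 together with its C6 epimer (3S,4aS,7aS)-3-hexadecyl-3,4a-dimethyltetrahydrofuro[3,2-c][1,2]dioxin-6(3H)-one F8, which is separated by chromatography; C6 is then formed without control.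

Step 6. β-Elimination may be incomplete, or the tetrahydrofuran may re-close by oxa-Michael addition during protonation and handling. The fallback sets out from 10 and returns at 12, replacing steps 6 and 7. The ether methine C–H next to the ring oxygen is oxidized with RuCl3 (cat.)/NaIO4 in CCl4/MeCN/H2O to (3aS,6aS)-5-hydroxy-5,6a-dimethyltetrahydrofuro[3,2-b]furan-2(3H)-one F4. DBU in CH2Cl2 then effects E1cB elimination in which the leaving hemiketal alkoxide collapses irreversibly to the ketone, giving 12 with loss of water.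

**Further compounds**

F1 | step 4 | 1-[(4S)-4-(ethenyloxy)-2-methylpentanoyl]pyrrolidine | C[C@H](OC=C)CC(C)C(=O)N1CCCC1
F2 | step 4 | N-[(4S)-4-(ethenyloxy)-2-methylpent-1-en-1-ylidene]pyrrolidinium triflate | C[C@H](OC=C)CC(C)=C=[N+]1CCCC1.[O-]S(=O)(=O)C(F)(F)F
F3 | step 4 | 1-[(1S,3S,5R)-3,5-dimethyl-2-oxabicyclo[3.2.0]heptan-6-ylidene]pyrrolidinium triflate | C[C@H]1C[C@]2(C)C(=[N+]3CCCC3)C[C@@H]2O1.[O-]S(=O)(=O)C(F)(F)F
F4 | step 6 | (3aS,6aS)-5-hydroxy-5,6a-dimethyltetrahydrofuro[3,2-b]furan-2(3H)-one | CC1(O)C[C@]2(C)OC(=O)C[C@@H]2O1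
F5 | step 9 | (5S)-5-methyl-5-(2-methyloctadec-2-en-1-yl)furan-2(5H)-one | CCCCCCCCCCCCCCCC=C(C)C[C@]1(C)OC(=O)C=C1
F6 | step 9 | (5S)-5-methyl-5-{2-methyl-2-[(triethylsilyl)peroxy]octadecyl}furan-2(5H)-one | CCCCCCCCCCCCCCCCC(C)(OO[Si](CC)(CC)CC)C[C@]1(C)OC(=O)C=C1
F7 | step 9 | (5S)-5-(2-hydroperoxy-2-methyloctadecyl)-5-methylfuran-2(5H)-one | CCCCCCCCCCCCCCCCC(C)(OO)C[C@]1(C)OC(=O)C=C1
F8 | step 9 | (3S,4aS,7aS)-3-hexadecyl-3,4a-dimethyltetrahydrofuro[3,2-c][1,2]dioxin-6(3H)-one | CCCCCCCCCCCCCCCC[C@@]1(C)C[C@]2(C)OC(=O)C[C@@H]2OO1
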